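Assumption: 4-(benzyloxy)-3-methoxybenzaldehyde (O-benzylvanillin) is bought as such, which saves the benzylation of vanillin. The chain is numbered C1 (ring carbon carrying the guaiacyl group) to C7 (benzylic CH2 of the 4-hydroxyphenyl arm); the target is then (1R,3R,5S,6R).

## Structural features

The target is a diarylheptanoid whose seven-carbon chain is folded into a tetrahydropyran, with the ring oxygen joining C1 and C5. C1 carries the 4-hydroxy-3-methoxyphenyl (guaiacyl) ring, C3 a free secondary hydroxyl, and C5 the exocyclic arm C6(OH)–C7H2–(4-hydroxyphenyl). The three ring substituents at C1, C3 and C5 are mutually cis and therefore all equatorial in the chair. C6 stands directly next to C5, with its hydroxyl anti to the ring oxygen when C4–C7 is drawn as a zigzag. The fragile point is the C1–O bond, a para-oxygenated benzylic ether that can ionise under acid and can be hydrogenolysed; the two phenols must also be masked through the organometallic steps. The real difficulty is absolute control of the 1,3-related pair C1/C3 and its relay to C5 and C6. The key step exploits the segment O–C1(aryl)–C2–C3(O) with cis aryl and oxygen, which is the retron of an endo oxa-[4+2] between a styrene (C1=C2) and a 1-oxadiene O=C5–C4=C3 that carries oxygen on C3 and an ester on C5. Because the all-cis ring is also the all-equatorial one, C5, which stays next to a carbonyl for much of the route, is self-correcting.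

## Logic of the disconnections

From 13 back to 12: the three O–CH2Ph bonds (two phenolic, one at C3–O) are cut. One kind of mask on all three oxygens means a single neutral unmasking at the end and full tolerance of the organometallic steps. The demand is that the hydrogenolysis spares the cyclic benzylic C1–O bond.

From 12 back to 11: the C6–H bond is cut, turning the carbinol into a ketone. C6 sits beside the ring oxygen, so a chelating hydride can read the configuration of C5. This removes one stereocentre. The demand is that chelated delivery dominates, since it gives the required anti C5–O/C6–O pair.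

From 11 back to 8 and 10 (made from 9): the C6–C7 bond is cut between an acyl electrophile and a benzylic nucleophile. The whole 4-oxyphenyl arm comes off as a purchasable benzylic chloride. The demand is a single addition to the acyl group and formation of 10 without homocoupling.

From 8 back to 7: the acyl C–N bond is cut, a pure change of acyl derivative. It is needed only so that the next step stops at the ketone. The demand is that C5 stays equatorial, which is its thermodynamic position.

From 7 back to 6: the C4–H and C5–H bonds are cut, revealing the C4=C5 enol ether. This removes the C5 stereocentre and exposes the cycloaddition retron. The demand is syn delivery of hydrogen anti to the C1 and C3 substituents, without loss of benzyl ethers or of the allylic C3–O bond.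

From 6 back to 2 and 5: the O–C1 and C2–C3 bonds are cut. This opens the ring and removes both remaining stereocentres in one stroke, leaving two achiral components of seven and four skeletal atoms. The demand is a catalyst that fixes the face of 5, an endo approach of the aryl group, and suppression of cationic oligomerisation of 2.

From 2 back to 1: the C1=C2 double bond is cut to an aldehyde and a one-carbon ylide. The aldehyde is commercial and non-enolisable. The only demand is careful handling of a polymerisable product.

From 5 back to 3 and 4: the C4–C5 bond is cut between the β-carbon of an enol ether and an oxalyl electrophile. Both partners are commercial. The demand is E geometry, which is the thermodynamic outcome for a push–pull enone.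

## Other disconnections considered

Alternative 1: The cut is made on both sides of C3 (C2–C3 and C3–C4), with C3 as a masked acyl dianion; no ring of the target is closed.
- Forward key step: 2-(tert-butyldimethylsilyl)-1,3-dithiane A2 is lithiated and opens the aryl oxirane A3 at its CH2 carbon (C2). A 1,4-Brook shift of silicon to the new C1 alkoxide regenerates the dithiane anion, which opens the C4–C5 epoxide A4 at C4 to give the open chain A1 in one flask.
- In its favour: high convergence, established anion-relay chemistry, and C5 and C6 fixed beforehand in A4 by independent, reliable asymmetric methods.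
- Against it here: A3 is an electron-rich styrene oxide, prone to Lewis-acid rearrangement and to attack at the benzylic carbon. A4 needs several steps of its own for two adjacent stereocentres. After A1, the dithiane must still be removed next to electron-rich arenes, the ring closed and the C3 carbonyl reduced. Ring closure at C1 with retention is only possible through the benzylic cation, so the C1 configuration bought with A3 is erased and re-set thermodynamically.
- Comparison: on precedent this plan is the better of the two, since every step is known chemistry while the chosen key step is not. On structure it is the equal or better in that A1 already holds all seven chain carbons and both arenes. On mechanism it forms two C–C bonds but creates no ring and no stereocentre, where the chosen step creates one ring and two stereocentres catalytically. On step economy it is clearly longer (about twelve steps against eight).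

Alternative 2: The cut is made at C1–C2 and C4–C5, with the ring oxygen, C1 and C5 drawn from furan.
- Forward key step: furan A6 and the zinc oxyallyl cation from 1,1,3,3-tetrabromoacetone A7 undergo [4+3] cycloaddition, with Zn–Cu debromination in the same flask, to give the meso bicyclic ketone A5.
- In its favour: the cheapest starting materials of all the plans, a scalable step, and a bicyclic frame that locks C1 and C5 cis and already places a carbonyl at C3.
- Against it here: A5 is achiral, so a desymmetrisation is needed. It contains neither arene. After cleavage of the two-carbon bridge, C1 carries a carbon atom where the target needs the guaiacyl ring directly attached, so that carbon must be excised (for example by decarboxylative arylation, which passes through a C1 radical and must re-establish the cis relationship). The C5 side needs homologation and the C6 stereocentre. The C3 carbonyl must also be reduced to the alcohol syn to the former bridge.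
- Comparison: in certainty of the cis C1/C5 relationship this plan is the equal of the chosen one, and in cost of materials it is the better. On structure it is poorly matched, because the cycloadduct carries none of the substituents, whereas 6 already carries the guaiacyl ring, the C3 oxygen and a C5 handle in the correct oxidation state. On step economy it is the longest of the four (well over twelve steps).

Alternative 3: The cut is made at C3–C4, with a temporary N–O bridge between C3 and the C5 oxygen.
- Forward key step: the nitrile oxide generated from the cinnamaldoxime A9 (chlorination and base, or NaOCl) adds to the terminal alkene of the (R)-allylic silyl ether A10, forming C3–C4 and O–C5 and giving the isoxazoline A8.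
- After A8: N–O cleavage (for example Mo(CO)6) would unveil the C5 hydroxyl and the C3 carbonyl conjugated to C1=C2. Conjugate ring closure of the C5 oxygen onto C1 under thermodynamic control gives the 1,5-cis ring, and hydride reduction at C3 gives the equatorial alcohol.
- In its favour: every operation is known chemistry. The regiochemistry of the cycloaddition is reliable, the inside-alkoxy effect favours the anti C5/C6 relationship the target needs, and the enone needed for ring closure appears automatically.
- Against it here: facial selectivity of nitrile oxide additions to acyclic allylic ethers is usually only moderate. The conjugated nitrile oxide can dimerise. A10 must first be made enantiopure in a separate asymmetric sequence (about three to four steps from 4-(benzyloxy)phenylacetaldehyde). An extra desilylation is needed, and the conjugate closure onto an electron-rich β-aryl enone is reversible and slow.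
- Comparison: on precedent this plan is better than the chosen one. On convergence it is roughly equal, since both join a guaiacyl C1–C3 unit to a C4–C7 or C3–C5 unit. On mechanism the chosen plan sets two ring stereocentres by catalyst control in the ring-forming step, while this plan relies on substrate control for C5 and thermodynamic control for C1 and C3. On step economy it is somewhat longer (about ten to eleven steps against eight).

Key step: step 3

## Route

Step 1
Reactants: 1 4-(benzyloxy)-3-methoxybenzaldehyde (O-benzylvanillin)
Product: 2 1-(benzyloxy)-2-methoxy-4-vinylbenzene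
Conditions: Ph3PCH3Br, KOt-Bu, THF, 0 °C to rt
Reagents that add atoms: methyltriphenylphosphonium bromide, C[P+](c1ccccc1)(c1ccccc1)c1ccccc1.[Br-]
Why: Wittig methylenation of a non-enolisable aryl aldehyde by the unstabilised ylide; the aryl ethers are inert to the base. The styrene should be kept cold with a trace of BHT and used promptly because it polymerises easily.

Step 2
Reactants: 3 benzyl vinyl ether; 4 ethyl chlorooxoacetate
Product: 5 ethyl (E)-4-(benzyloxy)-2-oxobut-3-enoate
Conditions: pyridine, CH2Cl2, 0 °C to rt
Reagents that add atoms: none
Why: Electrophilic C-acylation of the enol ether at its β-carbon by the acid chloride, followed by pyridine-assisted loss of HCl, is the standard entry to γ-alkoxy β,γ-unsaturated α-keto esters. The push–pull enone settles in the E geometry.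

Step 3
Reactants: 2 1-(benzyloxy)-2-methoxy-4-vinylbenzene; 5 ethyl (E)-4-(benzyloxy)-2-oxobut-3-enoate
Product: 6 ethyl (4R,6R)-4-(benzyloxy)-6-[4-(benzyloxy)-3-methoxyphenyl]-5,6-dihydro-4H-pyran-2-carboxylate (C1-aryl and C3-benzyloxy cis)
Conditions: Cu(OTf)2 (10 mol %), (S,S)-t-Bu-box [2,2'-(propane-2,2-diyl)bis((4S)-4-tert-butyl-4,5-dihydro-1,3-oxazole)] (11 mol %), 2,6-di-tert-butylpyridine (10 mol %), 3 Å MS, CH2Cl2, −40 to −20 °C, 2 added slowly to 5 (1.3 equiv)
Reagents that add atoms: none
Why: Proposed new method: the 1,2-dicarbonyl unit of 5 chelates the divalent copper centre of the Cu(OTf)2/bis(oxazoline) complex, which lowers the LUMO of the 1-oxadiene O=C5–C4=C3, so that the unsubstituted terminus C2 of 2 bonds to C3 while the positive charge growing at C1, stabilised by the para-benzyloxy group, is captured by the ketone oxygen. The dihydropyran thus closes by a concerted but asynchronous inverse-demand [4+2]; in the stepwise limit the closure is a 6-(enolendo)-exo-trig O-alkylation of the copper enolate by the benzylic cation. The closest known reaction type is the Cu(OTf)2/bis(oxazoline)-catalysed hetero-Diels–Alder of γ-alkoxy β,γ-unsaturated α-keto esters with alkyl vinyl ethers, and the extension rests on a 4-alkoxystyrene being only moderately less nucleophilic than such an ether. C3 is set by the ligand: in the square-planar chelate the tert-butyl groups should leave open the face that leads to 3R, an assignment made by analogy with other additions to α-dicarbonyl chelates of this catalyst, and the mirror-image ligand is the remedy should the sense be reversed. C1 is set relative to C3 by the endo orientation of the aryl group, which gives the 1,3-cis adduct, and a stepwise closure should favour the same isomer because both substituents then sit pseudo-equatorial. Regiochemistry is fixed by polarity, the nucleophilic CH2 of the styrene meeting the electrophilic γ-carbon. The selectivity most at stake is cycloaddition over cationic oligomerisation of 2, which is addressed by a low stationary concentration of 2, an excess of 5, low temperature, and a hindered pyridine that traps adventitious TfOH but cannot bind copper.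

Step 4
Reactants: 6 ethyl (4R,6R)-4-(benzyloxy)-6-[4-(benzyloxy)-3-methoxyphenyl]-5,6-dihydro-4H-pyran-2-carboxylate
Product: 7 ethyl (2S,4R,6R)-4-(benzyloxy)-6-[4-(benzyloxy)-3-methoxyphenyl]oxane-2-carboxylate (all-cis)
Conditions: H2 (1 atm), 5% Rh/Al2O3, EtOAc, rt
Reagents that add atoms: none
Why: Heterogeneous syn hydrogenation of the C4=C5 enol ether; rhodium on alumina at 1 atm saturates alkenes with little tendency to hydrogenolyse benzyl or allylic ethers. The pseudo-equatorial aryl and benzyloxy groups tilt toward one face of the half-chair, so hydrogen should add from the face bearing H1 and H3 and leave the ester equatorial and cis to both (5S).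

Step 5
Reactants: 7 ethyl (2S,4R,6R)-4-(benzyloxy)-6-[4-(benzyloxy)-3-methoxyphenyl]oxane-2-carboxylate
Product: 8 (2S,4R,6R)-4-(benzyloxy)-6-[4-(benzyloxy)-3-methoxyphenyl]-N-methoxy-N-methyloxane-2-carboxamide
Conditions: MeNHOMe·HCl, i-PrMgCl, THF, −20 to 0 °C
Reagents that add atoms: N,O-dimethylhydroxylamine hydrochloride, CNOC.Cl
Why: Direct aminolysis of the ester by the chloromagnesium amide (Weinreb amide formation). Any enolisation at C5 returns the equatorial, all-cis isomer, which is the thermodynamic one.

Step 6
Reactants: 8 (2S,4R,6R)-4-(benzyloxy)-6-[4-(benzyloxy)-3-methoxyphenyl]-N-methoxy-N-methyloxane-2-carboxamide; 9 4-(benzyloxy)benzyl chloride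
Product: 11 1-[(2S,4R,6R)-4-(benzyloxy)-6-[4-(benzyloxy)-3-methoxyphenyl]oxan-2-yl]-2-[4-(benzyloxy)phenyl]ethan-1-one, via 4-(benzyloxy)benzylmagnesium chloride 10 (not isolated)
Conditions: 9, Mg (I2-activated), 2-MeTHF, 0 °C, slow addition; then 8, THF, −20 to 0 °C; aq. NH4Cl
Reagents that add atoms: none
Why: Weinreb ketone synthesis: the Grignard reagent adds once to give a magnesium-chelated tetrahedral adduct that releases the ketone only on work-up, so neither over-addition nor enolisation of the benzylic ketone can occur in the flask. Slow, dilute, cold formation of 10 in 2-MeTHF limits Wurtz coupling.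

Step 7
Reactants: 11 1-[(2S,4R,6R)-4-(benzyloxy)-6-[4-(benzyloxy)-3-methoxyphenyl]oxan-2-yl]-2-[4-(benzyloxy)phenyl]ethan-1-one
Product: 12 (1R)-1-[(2S,4R,6R)-4-(benzyloxy)-6-[4-(benzyloxy)-3-methoxyphenyl]oxan-2-yl]-2-[4-(benzyloxy)phenyl]ethan-1-ol
Conditions: Zn(BH4)2, Et2O, −78 to −30 °C
Reagents that add atoms: none
Why: Cram-chelate reduction: zinc bridges the ketone oxygen and the ring oxygen in a five-membered chelate, and hydride arrives from the side of the C5–H bond, away from the ring CH2 (C4). This gives the anti relationship between the ring oxygen and the new hydroxyl, that is 6R.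

Step 8
Reactants: 12 (1R)-1-[(2S,4R,6R)-4-(benzyloxy)-6-[4-(benzyloxy)-3-methoxyphenyl]oxan-2-yl]-2-[4-(benzyloxy)phenyl]ethan-1-ol
Product: 13 (2S,4R,6R)-2-[(1R)-1-hydroxy-2-(4-hydroxyphenyl)ethyl]-6-(4-hydroxy-3-methoxyphenyl)oxan-4-ol (CNP0116327.2)
Conditions: H2 (1 atm), 10% Pd/C, EtOAc–EtOH, rt
Reagents that add atoms: none
Why: Catalytic hydrogenolysis of the two aryl benzyl ethers and the secondary alkyl benzyl ether in a neutral medium. The cyclic C1–O bond is a hindered secondary benzylic ether that should be cleaved far more slowly without acid, so the reaction is stopped as soon as debenzylation is complete.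

## Compound list

1 | 4-(benzyloxy)-3-methoxybenzaldehyde | COc1cc(C=O)ccc1OCc1ccccc1 | starting material
2 | 1-(benzyloxy)-2-methoxy-4-vinylbenzene | COc1cc(C=C)ccc1OCc1ccccc1 | intermediate
3 | benzyl vinyl ether | C=COCc1ccccc1 | starting material
4 | ethyl chlorooxoacetate | CCOC(=O)C(=O)Cl | starting material
5 | ethyl (E)-4-(benzyloxy)-2-oxobut-3-enoate | CCOC(=O)C(=O)/C=C/OCc1ccccc1 | intermediate
6 | ethyl (4R,6R)-4-(benzyloxy)-6-[4-(benzyloxy)-3-methoxyphenyl]-5,6-dihydro-4H-pyran-2-carboxylate | CCOC(=O)C1=C[C@H](OCc2ccccc2)C[C@H](c2ccc(OCc3ccccc3)c(OC)c2)O1 | intermediate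
7 | ethyl (2S,4R,6R)-4-(benzyloxy)-6-[4-(benzyloxy)-3-methoxyphenyl]oxane-2-carboxylate | COc1cc([C@H]2C[C@@H](OCc3ccccc3)C[C@@H](C(=O)OCC)O2)ccc1OCc1ccccc1 | intermediate
8 | (2S,4R,6R)-4-(benzyloxy)-6-[4-(benzyloxy)-3-methoxyphenyl]-N-methoxy-N-methyloxane-2-carboxamide | COc1cc([C@H]2C[C@@H](OCc3ccccc3)C[C@@H](C(=O)N(C)OC)O2)ccc1OCc1ccccc1 | intermediate
9 | 4-(benzyloxy)benzyl chloride | ClCc1ccc(OCc2ccccc2)cc1 | starting material
10 | 4-(benzyloxy)benzylmagnesium chloride | Cl[Mg]Cc1ccc(OCc2ccccc2)cc1 | intermediate
11 | 1-[(2S,4R,6R)-4-(benzyloxy)-6-[4-(benzyloxy)-3-methoxyphenyl]oxan-2-yl]-2-[4-(benzyloxy)phenyl]ethan-1-one | COc1cc([C@H]2C[C@@H](OCc3ccccc3)C[C@@H](C(=O)Cc3ccc(OCc4ccccc4)cc3)O2)ccc1OCc1ccccc1 | intermediate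
12 | (1R)-1-[(2S,4R,6R)-4-(benzyloxy)-6-[4-(benzyloxy)-3-methoxyphenyl]oxan-2-yl]-2-[4-(benzyloxy)phenyl]ethan-1-ol | COc1cc([C@H]2C[C@@H](OCc3ccccc3)C[C@@H]([C@H](O)Cc3ccc(OCc4ccccc4)cc3)O2)ccc1OCc1ccccc1 | intermediate
13 | (2S,4R,6R)-2-[(1R)-1-hydroxy-2-(4-hydroxyphenyl)ethyl]-6-(4-hydroxy-3-methoxyphenyl)oxan-4-ol | COc1cc([C@H]2C[C@@H](O)C[C@@H]([C@H](O)Cc3ccc(O)cc3)O2)ccc1O | target

## Step count and uncertain steps

Total: 8 steps. Longest linear sequence: 7 steps (steps 1, 3, 4, 5, 6, 7, 8 from 1; equally steps 2 to 8 from 3).

Stereochemical audit: C1 and C3 are set in step 3, C5 in step 4 and C6 in step 7. After step 3 no acidic step is used, so the benzylic C1–O bond is not ionised. C5 is enolisable in 7, 8 and 11, but its thermodynamic position is the required equatorial one.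

**Step 3 (key step).** Acid- or Lewis-acid-initiated cationic oligomerisation of the electron-rich styrene may outrun the cycloaddition, because the styrene is less nucleophilic toward the chelated heterodiene than a vinyl ether and its benzylic cation is long-lived. Incomplete endo preference or a weaker facial bias than with enol ethers is the second concern.

Fallback (known chemistry, from 1, returning at 7): a Prins cyclisation with the stereochemistry relayed from C5.
- Aldehyde 1 and the known hydroxy ester ethyl (2S)-2-hydroxypent-4-enoate F1 (obtainable from (S)-allylglycine by diazotisation with retention and esterification) are combined with CF3CO2H in CH2Cl2 at 0 °C to rt.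
- The aryl-stabilised E-oxocarbenium ion should cyclise through a chair with all substituents equatorial and be trapped equatorially at C3. This gives the all-cis trifluoroacetate ethyl (2S,4R,6R)-6-[4-(benzyloxy)-3-methoxyphenyl]-4-(trifluoroacetoxy)oxane-2-carboxylate F2.
- Oxonia-Cope scrambling is disfavoured because it would exchange the aryl-stabilised cation for an ester-destabilised one.
- Ethanolysis (K2CO3, EtOH) gives the alcohol ethyl (2S,4R,6R)-6-[4-(benzyloxy)-3-methoxyphenyl]-4-hydroxyoxane-2-carboxylate F3.
- Neutral O-benzylation (2-benzyloxy-1-methylpyridinium triflate, MgO, PhCF3, 85 °C) gives 7.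

**Step 4.** Three processes may interfere: partial saturation of the electron-rich arenes on rhodium, hydrogenolytic loss of the allylic C3 benzyloxy group, and insufficient facial discrimination because both ring substituents are only pseudo-equatorial.

Fallback (from 6, returning at 7): hydride conjugate reduction under thermodynamic control in place of surface hydrogenation.
- [(Ph3P)CuH]6 in toluene (or Cu(OAc)2/bisphosphine with a hydrosilane) delivers hydride to C4, and protonation of the enolate gives 7 together with its C5 epimer ethyl (2R,4R,6R)-4-(benzyloxy)-6-[4-(benzyloxy)-3-methoxyphenyl]oxane-2-carboxylate F4.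
- NaOEt in EtOH then equilibrates F4 to the all-equatorial 7.
- No leaving group lies β to the enolate, so elimination is not expected.

**Step 6.** Wurtz-type homocoupling during magnesium insertion into the electron-rich benzylic chloride may leave too little active reagent, and the basic reagent may deprotonate rather than add if the amide is hindered.

Fallback (from 8, returning at 11): the arm is built by forming the C7–aryl bond instead of C6–C7.
- MeMgBr (THF, 0 °C) converts 8 into the methyl ketone 1-[(2S,4R,6R)-4-(benzyloxy)-6-[4-(benzyloxy)-3-methoxyphenyl]oxan-2-yl]ethan-1-one F5.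
- Palladium-catalysed α-arylation of the methyl group with 1-(benzyloxy)-4-bromobenzene (Pd2(dba)3, Xantphos, NaOt-Bu, THF, 70 °C) gives 11.
- The tertiary, alkoxy-bearing C5 is too hindered to be arylated, and base-induced epimerisation there leads back to the required isomer.

**Step 7.** Chelation control may be eroded by competing non-chelated (Felkin–Anh) hydride delivery, since the ring oxygen is a hindered donor, and this would lower the anti selectivity at C6.

Fallback (from 11, returning at 12): the opposite epimer is made on purpose and inverted.
- The bulky, non-chelating LiBH(s-Bu)3 (THF, −78 °C) should give the syn alcohol (1S)-1-[(2S,4R,6R)-4-(benzyloxy)-6-[4-(benzyloxy)-3-methoxyphenyl]oxan-2-yl]-2-[4-(benzyloxy)phenyl]ethan-1-ol F6.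
- Mitsunobu inversion (4-nitrobenzoic acid, PPh3, DIAD, THF) gives the (1R)-4-nitrobenzoate F7.
- Methanolysis (K2CO3, MeOH) gives 12.
- Any syn material from the Zn(BH4)2 reduction can be recycled the same way.

**Step 8.** Hydrogenolytic opening of the ring at the benzylic C1–O bond may compete while the slower secondary alkyl benzyl ether at C3 is still being cleaved, because the para-oxygenated aryl group activates that bond.

Fallback (from 12, returning at 13, no new compound): electron-transfer debenzylation with lithium 4,4'-di-tert-butylbiphenylide (THF, −78 °C, then NH4Cl). The electron enters the unsubstituted phenyl ring of each benzyl group. The guaiacyl ring is electron-rich and becomes a phenoxide after the first cleavage, so it should resist reduction and the ring C1–O bond should stay intact.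

## Further compounds

F1 | step 3 | ethyl (2S)-2-hydroxypent-4-enoate | CCOC(=O)[C@@H](O)CC=C
F2 | step 3 | ethyl (2S,4R,6R)-6-[4-(benzyloxy)-3-methoxyphenyl]-4-(trifluoroacetoxy)oxane-2-carboxylate | COc1cc([C@H]2C[C@@H](OC(=O)C(F)(F)F)C[C@@H](C(=O)OCC)O2)ccc1OCc1ccccc1
F3 | step 3 | ethyl (2S,4R,6R)-6-[4-(benzyloxy)-3-methoxyphenyl]-4-hydroxyoxane-2-carboxylate | COc1cc([C@H]2C[C@@H](O)C[C@@H](C(=O)OCC)O2)ccc1OCc1ccccc1
F4 | step 4 | ethyl (2R,4R,6R)-4-(benzyloxy)-6-[4-(benzyloxy)-3-methoxyphenyl]oxane-2-carboxylate (C5 epimer of 7) | COc1cc([C@H]2C[C@@H](OCc3ccccc3)C[C@H](C(=O)OCC)O2)ccc1OCc1ccccc1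
F5 | step 6 | 1-[(2S,4R,6R)-4-(benzyloxy)-6-[4-(benzyloxy)-3-methoxyphenyl]oxan-2-yl]ethan-1-one | COc1cc([C@H]2C[C@@H](OCc3ccccc3)C[C@@H](C(C)=O)O2)ccc1OCc1ccccc1
F6 | step 7 | (1S)-1-[(2S,4R,6R)-4-(benzyloxy)-6-[4-(benzyloxy)-3-methoxyphenyl]oxan-2-yl]-2-[4-(benzyloxy)phenyl]ethan-1-ol | COc1cc([C@H]2C[C@@H](OCc3ccccc3)C[C@@H]([C@@H](O)Cc3ccc(OCc4ccccc4)cc3)O2)ccc1OCc1ccccc1
F7 | step 7 | (1R)-1-[(2S,4R,6R)-4-(benzyloxy)-6-[4-(benzyloxy)-3-methoxyphenyl]oxan-2-yl]-2-[4-(benzyloxy)phenyl]ethyl 4-nitrobenzoate | COc1cc([C@H]2C[C@@H](OCc3ccccc3)C[C@@H]([C@H](OC(=O)c3ccc(cc3)[N+](=O)[O-])Cc3ccc(OCc4ccccc4)cc3)O2)ccc1OCc1ccccc1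
F0 | step 8 | none | none
A1 | alternative 1 | (2S,3R)-3-(benzyloxy)-4-[4-(benzyloxy)phenyl]-1-{2-[(2R)-2-[4-(benzyloxy)-3-methoxyphenyl]-2-[(tert-butyldimethylsilyl)oxy]ethyl]-1,3-dithian-2-yl}butan-2-ol | COc1cc([C@H](O[Si](C)(C)C(C)(C)C)CC2(SCCCS2)C[C@H](O)[C@H](OCc2ccccc2)Cc2ccc(OCc3ccccc3)cc2)ccc1OCc1ccccc1
A2 | alternative 1 | tert-butyl(1,3-dithian-2-yl)dimethylsilane | CC(C)(C)[Si](C)(C)C1SCCCS1
A3 | alternative 1 | (2S)-2-[4-(benzyloxy)-3-methoxyphenyl]oxirane | COc1cc([C@H]2CO2)ccc1OCc1ccccc1
A4 | alternative 1 | (2S)-2-[(1R)-1-(benzyloxy)-2-[4-(benzyloxy)phenyl]ethyl]oxirane | C1O[C@@H]1[C@H](OCc1ccccc1)Cc1ccc(OCc2ccccc2)cc1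
A5 | alternative 2 | (1R,5S)-8-oxabicyclo[3.2.1]oct-6-en-3-one (meso) | O=C1C[C@H]2C=C[C@@H](C1)O2
A6 | alternative 2 | furan | c1ccoc1
A7 | alternative 2 | 1,1,3,3-tetrabromopropan-2-one | BrC(Br)C(=O)C(Br)Br
A8 | alternative 3 | (5S)-3-{(E)-2-[4-(benzyloxy)-3-methoxyphenyl]ethenyl}-5-{(1R)-2-[4-(benzyloxy)phenyl]-1-[(tert-butyldimethylsilyl)oxy]ethyl}-4,5-dihydro-1,2-oxazole | COc1cc(/C=C/C2=NO[C@H]([C@H](O[Si](C)(C)C(C)(C)C)Cc3ccc(OCc4ccccc4)cc3)C2)ccc1OCc1ccccc1
A9 | alternative 3 | (2E)-3-[4-(benzyloxy)-3-methoxyphenyl]prop-2-enal oxime | COc1cc(/C=C/C=NO)ccc1OCc1ccccc1
A10 | alternative 3 | tert-butyl({(2R)-1-[4-(benzyloxy)phenyl]but-3-en-2-yl}oxy)dimethylsilane | C=C[C@H](O[Si](C)(C)C(C)(C)C)Cc1ccc(OCc2ccccc2)cc1
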